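**Strategy.** Ring B carries oxygen at C6 and C8 (labdane numbering), and the quaternary ring-fusion carbon C10 lies β to C8, so C6–C5…C10–C9–C8 is a masked 1,5-diketone. The route rests on breaking the C5–C10 and C7–C8 bonds together. This unravels both rings to an open-chain triketone: a methyl ketone (C7–C6–C5) joined through the C4 quaternary centre and a three-carbon tether to a tetrasubstituted enone (C10=C9–C8=O) carrying a masked side chain. One base-mediated Michael/aldol-condensation cascade closes ring A and then ring B. C4 comes from a Claisen rearrangement; C9, C8 and C6 are adjusted afterwards, and enyne metathesis builds the diene.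

Key step: step 9

Remark: labdane numbering is used for the carbocyclic compounds (C18 = oxygenated CH2 on C4; C19, C20 and C17 = methyls on C4, C10 and C8). Compounds 1, 2, 6, 11 and 12 are taken as commercially available.

Step 1
Reactants: 1 tert-butyl(diphenyl)(prop-2-yn-1-yloxy)silane; 2 (benzyloxy)acetyl chloride
Product: 4 (E)-1-(benzyloxy)-5-[(tert-butyldiphenylsilyl)oxy]-4-methylpent-3-en-2-one, via alkenylalane 3 (not isolated)
Conditions: Me3Al, Cp2ZrCl2 (25 mol%), CH2Cl2, 0 °C to rt; volatiles removed; then 2, Pd(PPh3)4 (5 mol%), THF, 0 °C to rt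
Reagents that add atoms: trimethylaluminium, C[Al](C)C
Why: Zirconium-catalysed syn-carboalumination (Negishi) places CH3 on the internal and aluminium on the terminal alkyne carbon, and palladium-catalysed acylation of the alkenylalane with the acid chloride should proceed with retention of the E geometry.

Step 2
Reactants: 4 enone
Product: 5 (2S,3E)-1-(benzyloxy)-5-[(tert-butyldiphenylsilyl)oxy]-4-methylpent-3-en-2-ol
Conditions: (S)-2-methyl-CBS-oxazaborolidine (20 mol%), BH3·SMe2, THF, −30 °C
Reagents that add atoms: none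
Why: Corey–Bakshi–Shibata reduction in which the trisubstituted alkenyl group acts as the large substituent, so that the (S)-catalyst should deliver hydride to give the (S)-carbinol.

Step 3
Reactants: 5 allylic alcohol; 6 2-methoxypropene
Product: 8 (4R,5E)-7-(benzyloxy)-4-{[(tert-butyldiphenylsilyl)oxy]methyl}-4-methylhept-5-en-2-one, via allyl isopropenyl ether 7 (not isolated)
Conditions: 6 (10 equiv), propanoic acid (10 mol%), xylene, 140 °C, sealed tube
Reagents that add atoms: none
Why: Saucy–Marbet variant of the Claisen rearrangement, in which acid-catalysed exchange gives the allyl isopropenyl ether and its chair [3,3] shift with CH2OBn equatorial transfers the carbinol configuration suprafacially to the new quaternary centre C4 while forming the acetonyl arm and an E alkene.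

Step 4
Reactants: 8 unsaturated ketone
Product: 9 (4S)-4-{[(tert-butyldiphenylsilyl)oxy]methyl}-7-hydroxy-4-methylheptan-2-one
Conditions: H2 (1 atm), Pd/C (10 wt%), EtOAc–EtOH, rt
Reagents that add atoms: none
Why: Heterogeneous hydrogenation saturates the disubstituted alkene and hydrogenolyses the benzyl ether, while the ketone and the silyl ether are inert.

Step 5
Reactants: 9 keto alcohol
Product: 10 (4S)-4-{[(tert-butyldiphenylsilyl)oxy]methyl}-7-iodo-4-methylheptan-2-one
Conditions: I2, PPh3, imidazole, CH2Cl2, 0 °C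
Reagents that add atoms: iodine, II
Why: Appel-type iodination converts the unhindered primary alcohol into the iodide by SN2 displacement of its alkoxyphosphonium ion.

Step 6
Reactants: 11 pentane-2,4-dione; 12 (4-bromobut-1-yn-1-yl)trimethylsilane
Product: 13 3-[4-(trimethylsilyl)but-3-yn-1-yl]pentane-2,4-dione
Conditions: K2CO3, NaI (10 mol%), acetone, reflux
Reagents that add atoms: none
Why: Finkelstein-assisted C-alkylation of the acetylacetone enolate with a primary halide.

Step 7
Reactants: 13 alkylated diketone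
Product: 14 4-oxo-3-[4-(trimethylsilyl)but-3-yn-1-yl]pent-2-en-2-yl trifluoromethanesulfonate (E/Z mixture)
Conditions: NaH, THF, 0 °C; then Tf2O, −78 °C to 0 °C
Reagents that add atoms: trifluoromethanesulfonic anhydride, O=S(=O)(OS(=O)(=O)C(F)(F)F)C(F)(F)F
Why: O-sulfonylation of the sodium enolate of the 1,3-diketone gives the vinylogous acyl triflate, and both alkene isomers are usable because this geometry is lost later.

Step 8
Reactants: 10 iodide; 14 enol triflate
Product: 16 (4S)-4-{[(tert-butyldiphenylsilyl)oxy]methyl}-4,8-dimethyl-9-[4-(trimethylsilyl)but-3-yn-1-yl]undec-8-ene-2,10-dione, via alkylzinc iodide 15 (not isolated)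
Conditions: Zn dust (activated with 1,2-dibromoethane and Me3SiCl), DMA, 40 °C; then 14, PdCl2(dppf) (5 mol%), THF, rt to 45 °C
Reagents that add atoms: none
Why: Direct zinc insertion gives a ketone-tolerant alkylzinc iodide that should undergo Negishi cross-coupling with the electron-poor enol triflate, the silyl cap keeping the alkyne out of carbopalladation.

Step 9
Reactants: 16 triketone
Product: 20 (4S,5S,10R)-18-[(tert-butyldiphenylsilyl)oxy]-14,15-dinorlabd-8-en-13(16)-yn-6-one, via desilylated triketone 17 (not isolated), via Michael adduct 18 (not isolated), via potassium dienolate 19 (not isolated)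
Conditions: t-BuOK (5 equiv), t-BuOH–THF (1:1), 0 °C to 45 °C; then transfer into AcOH–THF at −78 °C
Reagents that add atoms: none
Why: tert-Butoxide first removes the alkynyl silyl group and equilibrates the ketone enolates; only the C5 enolate of the methyl ketone can reach the enone β-carbon C10 in a 6-exo-trig Michael addition (ring A, C5–C10), and the C7 enolate of the resulting 1,5-diketone then closes ring B on the C8 carbonyl by a 6-(enolendo)-exo-trig aldol addition followed by E1cB loss of water (C7–C8), the closest known reaction type being the Robinson-type intramolecular Michael/aldol condensation. Excess base converts the enone into the extended dienolate 19, which erases C9, and cold acetic acid protonates it at C7 to give the deconjugated ketone. C10 is set in a chair transition state with the enone arm equatorial and the C10 methyl axial, in which the small C4 methyl rather than CH2OTBDPS should take the position syn-axial to that methyl and eclipsed with the enolate (allylic 1,3-strain), so that the two methyls end up syn. C5 stays epimerisable and should settle as the trans ring fusion. The step needs regioselection between the C5 and C7 enolates and among the possible aldol partners; all other additions are reversible or lead to medium rings, and only the C5→C10/C7→C8 pathway is drained by irreversible dehydration. The facial bias from C4 is the weakest element.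

Step 10
Reactants: 20 deconjugated ketone
Product: 21 (4S,5S,9R,10S)-18-[(tert-butyldiphenylsilyl)oxy]-14,15-dinorlabd-7-en-13(16)-yn-6-one
Conditions: p-TsOH·H2O (10 mol%), CH2Cl2, 0 °C
Reagents that add atoms: none
Why: Acid-catalysed conjugation through the dienol, in which kinetic axial protonation at C9 on the face opposite to the adjacent axial C10 methyl should place H9 cis to H5 and the side chain equatorial.

Step 11
Reactants: 21 conjugated enone
Product: 22 (4S,5S,7R,8R,9S,10S)-18-[(tert-butyldiphenylsilyl)oxy]-7,8-epoxy-14,15-dinorlabd-13(16)-yn-6-one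
Conditions: dimethyldioxirane (acetone solution), CH2Cl2, 0 °C to rt
Reagents that add atoms: dimethyldioxirane, CC1(C)OO1
Why: Electrophilic epoxidation of the enone under neutral conditions (no C9 epimerisation) should occur on the face opposite to the axial C10 and C4 methyls, which puts the C8 oxygen on the face of H5 and H9.

Step 12
Reactants: 22 epoxy ketone
Product: 24 (4S,5S,6R,8S,9S,10R)-18-[(tert-butyldiphenylsilyl)oxy]-14,15-dinorlabd-13(16)-yne-6,8-diol, via β-hydroxy ketone 23 (not isolated)
Conditions: SmI2 (2.5 equiv), THF–MeOH, −78 °C; then SmI2 (3 equiv), H2O, Et3N, 0 °C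
Reagents that add atoms: none
Why: Single-electron reduction cleaves the α C–O bond of the epoxy ketone with retention at C8, and further electron transfer with water and amine reduces the ketone through a C6 organosamarium that should be protonated under thermodynamic control to the equatorial alcohol, the axial epimer being destabilised by three syn-axial methyl groups.

Step 13
Reactants: 24 silyl ether diol
Product: 25 (4S,5S,6R,8S,9S,10R)-14,15-dinorlabd-13(16)-yne-6,8,18-triol
Conditions: Bu4NF, AcOH, THF, rt
Reagents that add atoms: none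
Why: Fluoride-induced cleavage of the silyl ether, buffered with acetic acid.

Step 14
Reactants: 25 triol
Product: 26 (4S,5S,6R,8S,9S,10R)-6,8-dihydroxy-14,15-dinorlabd-13(16)-yn-18-yl acetate
Conditions: Ac2O (1.1 equiv), pyridine, CH2Cl2, −20 °C to 0 °C
Reagents that add atoms: acetic anhydride, CC(=O)OC(C)=O
Why: Acylation should discriminate the primary hydroxyl from the hindered equatorial secondary and the tertiary hydroxyls.

Step 15
Reactants: 26 alkyne
Product: 27 (4S,5S,6R,8S,9S,10R)-6,8-dihydroxylabda-13(16),14-dien-18-yl acetate (target)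
Conditions: second-generation Grubbs catalyst RuCl2(=CHPh)(PCy3)(H2IMes) (10 mol%), ethene (1 atm), CH2Cl2, 40 °C
Reagents that add atoms: ethene, C=C
Why: Ruthenium-catalysed enyne cross-metathesis of the terminal alkyne with ethene should give the 2-substituted 1,3-diene without touching the hydroxyls or the acetate.

**Compound list**

1 | tert-butyl(diphenyl)(prop-2-yn-1-yloxy)silane | C#CCO[Si](c1ccccc1)(c1ccccc1)C(C)(C)C | starting material
2 | (benzyloxy)acetyl chloride | O=C(Cl)COCc1ccccc1 | starting material
3 | (E)-{3-[(tert-butyldiphenylsilyl)oxy]-2-methylprop-1-en-1-yl}dimethylalumane (not isolated) | C[Al](C)/C=C(\C)CO[Si](c1ccccc1)(c1ccccc1)C(C)(C)C | intermediate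
4 | (E)-1-(benzyloxy)-5-[(tert-butyldiphenylsilyl)oxy]-4-methylpent-3-en-2-one | O=C(COCc1ccccc1)/C=C(\C)CO[Si](c1ccccc1)(c1ccccc1)C(C)(C)C | intermediate
5 | (2S,3E)-1-(benzyloxy)-5-[(tert-butyldiphenylsilyl)oxy]-4-methylpent-3-en-2-ol | O[C@H](COCc1ccccc1)/C=C(\C)CO[Si](c1ccccc1)(c1ccccc1)C(C)(C)C | intermediate
6 | 2-methoxypropene | COC(C)=C | starting material
7 | tert-butyl{[(2E,4S)-5-(benzyloxy)-2-methyl-4-(prop-1-en-2-yloxy)pent-2-en-1-yl]oxy}diphenylsilane (not isolated) | C=C(C)O[C@H](COCc1ccccc1)/C=C(\C)CO[Si](c1ccccc1)(c1ccccc1)C(C)(C)C | intermediate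
8 | (4R,5E)-7-(benzyloxy)-4-{[(tert-butyldiphenylsilyl)oxy]methyl}-4-methylhept-5-en-2-one | CC(=O)C[C@@](C)(CO[Si](c1ccccc1)(c1ccccc1)C(C)(C)C)/C=C/COCc1ccccc1 | intermediate
9 | (4S)-4-{[(tert-butyldiphenylsilyl)oxy]methyl}-7-hydroxy-4-methylheptan-2-one | CC(=O)C[C@@](C)(CO[Si](c1ccccc1)(c1ccccc1)C(C)(C)C)CCCO | intermediate
10 | (4S)-4-{[(tert-butyldiphenylsilyl)oxy]methyl}-7-iodo-4-methylheptan-2-one | CC(=O)C[C@@](C)(CO[Si](c1ccccc1)(c1ccccc1)C(C)(C)C)CCCI | intermediate
11 | pentane-2,4-dione | CC(=O)CC(C)=O | starting material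
12 | (4-bromobut-1-yn-1-yl)trimethylsilane | BrCCC#C[Si](C)(C)C | starting material
13 | 3-[4-(trimethylsilyl)but-3-yn-1-yl]pentane-2,4-dione | CC(=O)C(CCC#C[Si](C)(C)C)C(C)=O | intermediate
14 | 4-oxo-3-[4-(trimethylsilyl)but-3-yn-1-yl]pent-2-en-2-yl trifluoromethanesulfonate (E/Z mixture) | CC(=O)C(CCC#C[Si](C)(C)C)=C(C)OS(=O)(=O)C(F)(F)F | intermediate
15 | {(4S)-4-{[(tert-butyldiphenylsilyl)oxy]methyl}-4-methyl-6-oxoheptyl}zinc iodide (not isolated) | CC(=O)C[C@@](C)(CO[Si](c1ccccc1)(c1ccccc1)C(C)(C)C)CCC[Zn]I | intermediate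
16 | (4S)-4-{[(tert-butyldiphenylsilyl)oxy]methyl}-4,8-dimethyl-9-[4-(trimethylsilyl)but-3-yn-1-yl]undec-8-ene-2,10-dione (E/Z mixture) | CC(=O)C[C@@](C)(CO[Si](c1ccccc1)(c1ccccc1)C(C)(C)C)CCCC(C)=C(CCC#C[Si](C)(C)C)C(C)=O | intermediate
17 | (4S)-9-(but-3-yn-1-yl)-4-{[(tert-butyldiphenylsilyl)oxy]methyl}-4,8-dimethylundec-8-ene-2,10-dione (not isolated) | CC(=O)C[C@@](C)(CO[Si](c1ccccc1)(c1ccccc1)C(C)(C)C)CCCC(C)=C(CCC#C)C(C)=O | intermediate
18 | Michael adduct (not isolated): ring A cyclohexane (4S,5S,10S) with acetyl on C5 and 2-oxohept-6-yn-3-yl on C10 trans-diequatorial, C10 methyl axial and syn to the C4 methyl, CH2OTBDPS equatorial, C9 epimers | C#CCCC(C(C)=O)[C@]1(C)CCC[C@](C)(CO[Si](c4ccccc4)(c5ccccc5)C(C)(C)C)[C@H]1C(C)=O | intermediate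
19 | potassium 6,8(9)-dienolate of the bicyclic ketone, (4S,5S,10R) (not isolated) | C#CCCC=1[C@]2(C)CCC[C@](C)(CO[Si](c4ccccc4)(c5ccccc5)C(C)(C)C)[C@H]2C([O-])=CC=1C.[K+] | intermediate
20 | (4S,5S,10R)-18-[(tert-butyldiphenylsilyl)oxy]-14,15-dinorlabd-8-en-13(16)-yn-6-one (trans-fused) | C#CCCC=1[C@]2(C)CCC[C@](C)(CO[Si](c4ccccc4)(c5ccccc5)C(C)(C)C)[C@H]2C(=O)CC=1C | intermediate
21 | (4S,5S,9R,10S)-18-[(tert-butyldiphenylsilyl)oxy]-14,15-dinorlabd-7-en-13(16)-yn-6-one (H9 cis to H5) | C#CCC[C@H]1[C@]2(C)CCC[C@](C)(CO[Si](c4ccccc4)(c5ccccc5)C(C)(C)C)[C@H]2C(=O)C=C1C | intermediate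
22 | (4S,5S,7R,8R,9S,10S)-18-[(tert-butyldiphenylsilyl)oxy]-7,8-epoxy-14,15-dinorlabd-13(16)-yn-6-one (epoxide on the face of H5 and H9) | C#CCC[C@H]1[C@]2(C)CCC[C@](C)(CO[Si](c4ccccc4)(c5ccccc5)C(C)(C)C)[C@H]2C(=O)[C@@H]3O[C@]13C | intermediate
23 | (4S,5S,8S,9S,10S)-18-[(tert-butyldiphenylsilyl)oxy]-8-hydroxy-14,15-dinorlabd-13(16)-yn-6-one (not isolated) | C#CCC[C@H]1[C@]2(C)CCC[C@](C)(CO[Si](c4ccccc4)(c5ccccc5)C(C)(C)C)[C@H]2C(=O)C[C@]1(C)O | intermediate
24 | (4S,5S,6R,8S,9S,10R)-18-[(tert-butyldiphenylsilyl)oxy]-14,15-dinorlabd-13(16)-yne-6,8-diol | C#CCC[C@H]1[C@]2(C)CCC[C@](C)(CO[Si](c4ccccc4)(c5ccccc5)C(C)(C)C)[C@H]2[C@H](O)C[C@]1(C)O | intermediate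
25 | (4S,5S,6R,8S,9S,10R)-14,15-dinorlabd-13(16)-yne-6,8,18-triol | C#CCC[C@H]1[C@]2(C)CCC[C@](C)(CO)[C@H]2[C@H](O)C[C@]1(C)O | intermediate
26 | (4S,5S,6R,8S,9S,10R)-6,8-dihydroxy-14,15-dinorlabd-13(16)-yn-18-yl acetate | C#CCC[C@H]1[C@]2(C)CCC[C@](C)(COC(C)=O)[C@H]2[C@H](O)C[C@]1(C)O | intermediate
27 | (4S,5S,6R,8S,9S,10R)-6,8-dihydroxylabda-13(16),14-dien-18-yl acetate (CNP0317825.1) | C=CC(=C)CC[C@H]1[C@]2(C)CCC[C@](C)(COC(C)=O)[C@H]2[C@H](O)C[C@]1(C)O | target

**Step count.** Total: 15 steps. Longest linear sequence: 13 steps (steps 1–5 and 8–15).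

**Steps most likely to fail**

Step 9. The conjugate addition of the hindered C5 enolate to the fully substituted enone terminus may be too slow, so that reversible γ-deprotonation and retro-aldol traffic consume the material. It may also close ring A with poor facial discrimination relative to C4. Fallback: leave the anionic manifold for an acid-mediated cyclisation. Setting out from 16, p-TsOH·H2O in toluene at reflux with removal of water (enol addition to the O-protonated enone, then acid-catalysed aldol condensation) should give the C-silylated conjugated enone F1 as a C9 epimer mixture. Exposure of F1 to t-BuOK in t-BuOH–THF followed by the cold AcOH quench (desilylation, dienolate formation, kinetic protonation) returns to 20.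

Step 10. Protonation of the dienol may occur on both faces of C9, or the acid may equilibrate C9 towards the epimer with the pseudoaxial side chain. Fallback: create C8 and C9 in one syn addition instead. From 20, SmI2–H2O–Et3N reduction should give the equatorial homoallylic alcohol F2. Co2(CO)8 then masks the alkyne as its hexacarbonyldicobalt complex F3. Hydroboration of the tetrasubstituted C8=C9 bond with BH3·THF on the face opposite to the C10 methyl (boron at the less hindered C8), followed by work-up with excess trimethylamine N-oxide, which oxidises the C–B bond with retention and strips the cobalt, joins the route again at 24.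

Step 12. The C6 ketyl or organosamarium may be protonated from the open face and give the axial alcohol, or the β-hydroxy ketone may lose water. Fallback: separate the two reductions. From 22, SmI2 (2.2 equiv) in THF–MeOH at −78 °C stops at 23, which is isolated. NaBH4 reduces it from the open face to the axial C6 epimer F4. Meerwein–Ponndorf–Verley/Oppenauer equilibration (Al(Oi-Pr)3 (20 mol%), i-PrOH, a trace of acetone, toluene, reflux) then drives F4 to the far more stable equatorial alcohol 24.

**Further compounds**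

F1 | step 9 | (4S,5S,10S)-18-[(tert-butyldiphenylsilyl)oxy]-16-(trimethylsilyl)-14,15-dinorlabd-7-en-13(16)-yn-6-one (C9 epimers) | C[Si](C)(C)C#CCCC1[C@]2(C)CCC[C@](C)(CO[Si](c4ccccc4)(c5ccccc5)C(C)(C)C)[C@H]2C(=O)C=C1C
F2 | step 10 | (4S,5S,6R,10R)-18-[(tert-butyldiphenylsilyl)oxy]-14,15-dinorlabd-8-en-13(16)-yn-6-ol | C#CCCC=1[C@]2(C)CCC[C@](C)(CO[Si](c4ccccc4)(c5ccccc5)C(C)(C)C)[C@H]2[C@H](O)CC=1C
F3 | step 10 | Co2(CO)6 complex of the alkyne of F2 (written as its components) | C#CCCC=1[C@]2(C)CCC[C@](C)(CO[Si](c4ccccc4)(c5ccccc5)C(C)(C)C)[C@H]2[C@H](O)CC=1C.[Co].[Co].[C-]#[O+].[C-]#[O+].[C-]#[O+].[C-]#[O+].[C-]#[O+].[C-]#[O+]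
F4 | step 12 | (4S,5S,6S,8S,9S,10R)-18-[(tert-butyldiphenylsilyl)oxy]-14,15-dinorlabd-13(16)-yne-6,8-diol (axial C6 hydroxyl) | C#CCC[C@H]1[C@]2(C)CCC[C@](C)(CO[Si](c4ccccc4)(c5ccccc5)C(C)(C)C)[C@H]2[C@@H](O)C[C@]1(C)O
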